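**Plan**
1. Retrosynthesis: the enone C=C is cut by an aldol condensation and its ketone traced to a vinyl group (Wacker). The oxepane (O1, C2H2, C3=CH, C4, C5, C6–OH, C7 quaternary) is then cut at C2–C3 and C5–C6 in one operation, which frees C3–C4–C5 plus the exocyclic carbon as ethyl cyclopropylideneacetate.
2. Enabling feature: the sp2 ring carbon C3 lies between the ether methylene C2 and, two methylenes on, the carbinol C6, and both C2 and C6 hang on O1–C7. A radical at C2 and an aldehyde at C6 can therefore bracket a cyclopropylidene acetate that opens on radical addition: a radical–polar (4+3) annulation.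
3. Forward: (S)-β-citronellene → allylic oxidation, asymmetric epoxidation, hydride opening → diazoacetate, O–H insertion, hydrolysis/oxidation → aldehyde acid → annulation (ring formed) → ketone, reduction, ester reduction, silylation → Wacker, aldol condensation (chain completed), desilylation.
4. Stereochemistry: the side-chain methyl centre is bought with citronellene; C7 comes from the Sharpless epoxidation; C6 from a CBS reduction of the ring ketone (reagent control); the exocyclic (E)-alkene from the cyclopropylcarbinyl radical opening; the enone (E) from the E1cB elimination.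

Key step: step 7

Assumption: (S)-β-citronellene of high enantiomeric purity and ethyl cyclopropylideneacetate are taken as purchasable (the latter is otherwise one Wittig step from (1-ethoxycyclopropoxy)trimethylsilane).

**Step 1**
Reactants: 1 (S)-3,7-dimethylocta-1,6-diene
Product: 2 (2E,6S)-2,6-dimethylocta-2,7-dien-1-ol
Conditions: SeO2 (0.1 equiv), t-BuOOH, salicylic acid (cat.), CH2Cl2, rt
Reagents that add atoms: tert-butyl hydroperoxide CC(C)(C)OO
Why: Catalytic SeO2 allylic oxidation (ene reaction then [2,3]-sigmatropic shift) should hydroxylate the (E)-methyl of the trisubstituted alkene and leave the less electron-rich vinyl group untouched; no stereocentre is formed.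

**Step 2**
Reactants: 2 (2E,6S)-2,6-dimethylocta-2,7-dien-1-ol
Product: 3 [(2R,3R)-2-methyl-3-[(3S)-3-methylpent-4-en-1-yl]oxiran-2-yl]methanol
Conditions: Ti(OiPr)4 (cat.), D-(−)-diethyl tartrate (cat.), t-BuOOH, 4 Å molecular sieves, CH2Cl2, −20 °C
Reagents that add atoms: tert-butyl hydroperoxide CC(C)(C)OO
Why: Sharpless asymmetric epoxidation, in which the titanium tartrate complex of D-(−)-diethyl tartrate delivers oxygen to one face of the allylic alcohol and so fixes the methyl-bearing epoxide carbon (the later C7), while the isolated vinyl group is not epoxidised.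

**Step 3**
Reactants: 3 [(2R,3R)-2-methyl-3-[(3S)-3-methylpent-4-en-1-yl]oxiran-2-yl]methanol
Product: 4 (2S,6S)-2,6-dimethyloct-7-ene-1,2-diol
Conditions: LiAlH4, THF, 0 °C → rt
Reagents that add atoms: none
Why: Regioselective reductive epoxide opening, in which hydride attacks the less substituted epoxide carbon by SN2, so the C–O bond at the fully substituted carbon is untouched and its configuration is kept in the tertiary alcohol.

**Step 4**
Reactants: 4 (2S,6S)-2,6-dimethyloct-7-ene-1,2-diol
Product: 6 (2S,6S)-2-hydroxy-2,6-dimethyloct-7-en-1-yl diazoacetate, via bromoacetate 5 (not isolated)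
Conditions: BrCH2COBr, NaHCO3, MeCN, 0 °C; then TsNHNHTs, DBU, THF, 0 °C
Reagents that add atoms: bromoacetyl bromide O=C(Br)CBr; N,N'-ditosylhydrazine Cc1ccc(cc1)S(=O)(=O)NNS(=O)(=O)c1ccc(C)cc1
Why: Chemoselective acylation of the primary hydroxyl followed by the ditosylhydrazine diazo synthesis (N-alkylation, then loss of two sulfinates) should give the diazoacetate without touching the tertiary alcohol.

**Step 5**
Reactants: 6 (2S,6S)-2-hydroxy-2,6-dimethyloct-7-en-1-yl diazoacetate
Product: 7 (5S)-5-methyl-5-[(4S)-4-methylhex-5-en-1-yl]-1,4-dioxan-2-one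
Conditions: Rh2(OAc)4 (1 mol%), CH2Cl2, rt, slow addition
Reagents that add atoms: none
Why: Rhodium carbenoid O–H insertion into the tertiary hydroxyl closes the six-membered dioxanone under neutral conditions, which etherifies the hindered oxygen with the future C2 carbon without acyl migration and without touching the stereocentre.

**Step 6**
Reactants: 7 (5S)-5-methyl-5-[(4S)-4-methylhex-5-en-1-yl]-1,4-dioxan-2-one
Product: 9 {[(2S,6S)-2,6-dimethyl-1-oxooct-7-en-2-yl]oxy}acetic acid, via lithium hydroxy carboxylate 8 (not isolated)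
Conditions: LiOH, THF/H2O, 0 °C; evaporate; IBX, DMSO, rt; then 1 M HCl to pH 3
Reagents that add atoms: lithium hydroxide [Li+].[OH-]
Why: Saponification opens the lactone to a carboxylate that cannot relactonise, and IBX oxidation of the primary alcohol should stop at the non-enolisable α-alkoxy aldehyde.

**Step 7**
Reactants: 9 {[(2S,6S)-2,6-dimethyl-1-oxooct-7-en-2-yl]oxy}acetic acid; 10 ethyl cyclopropylideneacetate
Product: 11 ethyl (2E)-[(7S)-6-hydroxy-7-methyl-7-[(4S)-4-methylhex-5-en-1-yl]oxepan-3-ylidene]acetate (both C6 epimers)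
Conditions: 4CzIPN (2 mol%), CrCl3 (15 mol%), 4,4'-di-tert-butyl-2,2'-bipyridine (15 mol%), 2,6-lutidine (1 equiv), 10 (3 equiv), DMF (0.02 M), blue LEDs, rt
Reagents that add atoms: none
Why: Proposed new method: excited 4CzIPN oxidises the carboxylate of 9 and loss of CO2 gives a nucleophilic α-alkoxymethyl radical that adds to the strained ring carbon (the enoate β-carbon) of 10; the α-ester cyclopropylcarbinyl radical then opens to a primary homoallyl radical as the C=C bond moves into conjugation with the ester, divalent chromium (regenerated by the reduced photocatalyst) captures that radical, and the alkylchromium adds to the aldehyde, the lutidinium ion freeing the product from the trivalent chromium alkoxide. The closest known reaction types are the decarboxylative Giese addition of α-alkoxy acids and the three-component dialkylation of 1,3-dienes with aldehydes under dual photoredox and chromium catalysis, here with a radical-clock ring opening in place of the allyl shift. The oxepane closes by 7-exo-trig addition of the alkylchromium to the aldehyde carbon (Nozaki–Hiyama type), after the C2–C3 bond has been made in the intermolecular radical step. The (E) geometry is set in the ring opening, because in the bisected cyclopropylcarbinyl radical the ester lies anti to the new CH2O substituent and ends up trans to it; the carbinol centre C6 is not controlled (methyl and methylene on C7 are too alike), and both epimers go on to steps 8 and 9. The step needs radical attack at the ring carbon of 10 (secured by enoate polarity and strain release), ring opening before reduction of the ester-stabilised radical (secured by the low stationary concentration of divalent chromium) and intramolecular, aldehyde-selective capture (secured by organochromium chemoselectivity and dilution).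

**Step 8**
Reactants: 11 ethyl (2E)-[(7S)-6-hydroxy-7-methyl-7-[(4S)-4-methylhex-5-en-1-yl]oxepan-3-ylidene]acetate (both C6 epimers)
Product: 12 ethyl (2E)-[(7S)-7-methyl-7-[(4S)-4-methylhex-5-en-1-yl]-6-oxooxepan-3-ylidene]acetate
Conditions: Dess–Martin periodinane, CH2Cl2, 0 °C → rt
Reagents that add atoms: none
Why: Dess–Martin oxidation converts both carbinol epimers into one ketone and so removes the uncontrolled stereocentre.

**Step 9**
Reactants: 12 ethyl (2E)-[(7S)-7-methyl-7-[(4S)-4-methylhex-5-en-1-yl]-6-oxooxepan-3-ylidene]acetate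
Product: 13 ethyl (2E)-[(6R,7S)-6-hydroxy-7-methyl-7-[(4S)-4-methylhex-5-en-1-yl]oxepan-3-ylidene]acetate
Conditions: (S)-2-methyl-CBS-oxazaborolidine (0.2 equiv), catecholborane, toluene, −78 °C
Reagents that add atoms: none
Why: Corey–Bakshi–Shibata reduction, in which the (S)-oxazaborolidine tells the fully substituted α-carbon (large) from the ring methylene (small) and should give the (6R)-alcohol by reagent control, while catecholborane at low temperature spares the enoate and the terminal alkene.

**Step 10**
Reactants: 13 ethyl (2E)-[(6R,7S)-6-hydroxy-7-methyl-7-[(4S)-4-methylhex-5-en-1-yl]oxepan-3-ylidene]acetate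
Product: 14 (2S,3R,6E)-6-(2-hydroxyethylidene)-2-methyl-2-[(4S)-4-methylhex-5-en-1-yl]oxepan-3-ol
Conditions: i-Bu2AlH (4 equiv), CH2Cl2, −78 °C; Rochelle salt work-up
Reagents that add atoms: none
Why: 1,2-Reduction of the α,β-unsaturated ester with i-Bu2AlH should give the allylic alcohol with the (E) geometry intact.

**Step 11**
Reactants: 14 (2S,3R,6E)-6-(2-hydroxyethylidene)-2-methyl-2-[(4S)-4-methylhex-5-en-1-yl]oxepan-3-ol
Product: 15 (2S,3R,6E)-3-[(tert-butyldimethylsilyl)oxy]-6-{2-[(tert-butyldimethylsilyl)oxy]ethylidene}-2-methyl-2-[(4S)-4-methylhex-5-en-1-yl]oxepane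
Conditions: TBSOTf (2.5 equiv), 2,6-lutidine, CH2Cl2, −78 → 0 °C
Reagents that add atoms: tert-butyldimethylsilyl trifluoromethanesulfonate CC(C)(C)[Si](C)(C)OS(=O)(=O)C(F)(F)F
Why: Silyl triflate silylation protects the primary allylic and the hindered secondary hydroxyl for the enolate chemistry that follows.

**Step 12**
Reactants: 15 (2S,3R,6E)-3-[(tert-butyldimethylsilyl)oxy]-6-{2-[(tert-butyldimethylsilyl)oxy]ethylidene}-2-methyl-2-[(4S)-4-methylhex-5-en-1-yl]oxepane
Product: 16 (3S)-6-[(2S,3R,6E)-3-[(tert-butyldimethylsilyl)oxy]-6-{2-[(tert-butyldimethylsilyl)oxy]ethylidene}-2-methyloxepan-2-yl]-3-methylhexan-2-one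
Conditions: PdCl2(quinox) (5 mol%; quinox = 2-(4,5-dihydrooxazol-2-yl)quinoline), AgSbF6 (12 mol%), aq. t-BuOOH, CH2Cl2, 0 °C → rt
Reagents that add atoms: tert-butyl hydroperoxide CC(C)(C)OO
Why: Wacker oxidation of the monosubstituted alkene should give the methyl ketone with Markovnikov selectivity (the peroxide-mediated variant is chosen to suppress double-bond migration), while the hindered trisubstituted exocyclic alkene does not react.

**Step 13**
Reactants: 17 methyl 2-hydroxy-2-methylpropanoate
Product: 18 methyl 2-methyl-2-[(triethylsilyl)oxy]propanoate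
Conditions: Et3SiOTf, 2,6-lutidine, CH2Cl2, 0 °C
Reagents that add atoms: triethylsilyl trifluoromethanesulfonate CC[Si](CC)(CC)OS(=O)(=O)C(F)(F)F
Why: Silyl triflate silylation of the tertiary alcohol.

**Step 14**
Reactants: 18 methyl 2-methyl-2-[(triethylsilyl)oxy]propanoate
Product: 19 2-methyl-2-[(triethylsilyl)oxy]propanal
Conditions: i-Bu2AlH (1.1 equiv), CH2Cl2, −78 °C
Reagents that add atoms: none
Why: Partial reduction of the ester with i-Bu2AlH at low temperature should stop at the aldehyde because the aluminium hemiacetal is stable until work-up.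

**Step 15**
Reactants: 16 (3S)-6-[(2S,3R,6E)-3-[(tert-butyldimethylsilyl)oxy]-6-{2-[(tert-butyldimethylsilyl)oxy]ethylidene}-2-methyloxepan-2-yl]-3-methylhexan-2-one; 19 2-methyl-2-[(triethylsilyl)oxy]propanal
Product: 22 (3E,6S)-9-[(2S,3R,6E)-3-[(tert-butyldimethylsilyl)oxy]-6-{2-[(tert-butyldimethylsilyl)oxy]ethylidene}-2-methyloxepan-2-yl]-2,6-dimethyl-2-[(triethylsilyl)oxy]non-3-en-5-one, via aldol adduct 20 (not isolated), via mesylate 21 (not isolated)
Conditions: LiN(i-Pr)2, THF, −78 °C; 19; then MsCl, −78 → 0 °C; DBU, rt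
Reagents that add atoms: none
Why: Aldol condensation by kinetic deprotonation at the methyl group, addition to the non-enolisable aldehyde, mesylation of the aldolate and E1cB elimination should give the (E)-enone as the thermodynamic outcome, and the methyl-bearing stereocentre on the other side of the ketone is not deprotonated under kinetic conditions.

**Step 16**
Reactants: 22 (3E,6S)-9-[(2S,3R,6E)-3-[(tert-butyldimethylsilyl)oxy]-6-{2-[(tert-butyldimethylsilyl)oxy]ethylidene}-2-methyloxepan-2-yl]-2,6-dimethyl-2-[(triethylsilyl)oxy]non-3-en-5-one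
Product: 23 (3E,6S)-2-hydroxy-9-[(2S,3R,6E)-3-hydroxy-6-(2-hydroxyethylidene)-2-methyloxepan-2-yl]-2,6-dimethylnon-3-en-5-one
Conditions: HF·pyridine, pyridine, THF, 0 °C → rt
Reagents that add atoms: none
Why: Fluoride-mediated cleavage of the three silyl ethers under buffered conditions should free the triol without epimerising the α-methyl ketone or ionising the tertiary allylic alcohol.

**Compound list**
1 | (S)-3,7-dimethylocta-1,6-diene ((S)-β-citronellene) | C[C@@H](CCC=C(C)C)C=C | starting material
2 | (2E,6S)-2,6-dimethylocta-2,7-dien-1-ol | C[C@@H](CC/C=C(\C)CO)C=C | intermediate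
3 | [(2R,3R)-2-methyl-3-[(3S)-3-methylpent-4-en-1-yl]oxiran-2-yl]methanol | OC[C@@]1(C)O[C@@H]1CC[C@H](C)C=C | intermediate
4 | (2S,6S)-2,6-dimethyloct-7-ene-1,2-diol | OC[C@@](C)(O)CCC[C@H](C)C=C | intermediate
5 | (2S,6S)-2-hydroxy-2,6-dimethyloct-7-en-1-yl bromoacetate | BrCC(=O)OC[C@@](C)(O)CCC[C@H](C)C=C | intermediate
6 | (2S,6S)-2-hydroxy-2,6-dimethyloct-7-en-1-yl diazoacetate | [N-]=[N+]=CC(=O)OC[C@@](C)(O)CCC[C@H](C)C=C | intermediate
7 | (5S)-5-methyl-5-[(4S)-4-methylhex-5-en-1-yl]-1,4-dioxan-2-one | O=C1CO[C@@](C)(CCC[C@H](C)C=C)CO1 | intermediate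
8 | lithium {[(2S,6S)-1-hydroxy-2,6-dimethyloct-7-en-2-yl]oxy}acetate | [Li+].[O-]C(=O)CO[C@](C)(CO)CCC[C@H](C)C=C | intermediate
9 | {[(2S,6S)-2,6-dimethyl-1-oxooct-7-en-2-yl]oxy}acetic acid | O=C[C@@](C)(OCC(=O)O)CCC[C@H](C)C=C | intermediate
10 | ethyl cyclopropylideneacetate | CCOC(=O)C=C1CC1 | starting material
11 | ethyl (2E)-[(7S)-6-hydroxy-7-methyl-7-[(4S)-4-methylhex-5-en-1-yl]oxepan-3-ylidene]acetate (both C6 epimers) | C=C[C@@H](C)CCC[C@]1(C)OC/C(=C/C(=O)OCC)CCC1O | intermediate
12 | ethyl (2E)-[(7S)-7-methyl-7-[(4S)-4-methylhex-5-en-1-yl]-6-oxooxepan-3-ylidene]acetate | C=C[C@@H](C)CCC[C@]1(C)OC/C(=C/C(=O)OCC)CCC1=O | intermediate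
13 | ethyl (2E)-[(6R,7S)-6-hydroxy-7-methyl-7-[(4S)-4-methylhex-5-en-1-yl]oxepan-3-ylidene]acetate | C=C[C@@H](C)CCC[C@]1(C)OC/C(=C/C(=O)OCC)CC[C@H]1O | intermediate
14 | (2S,3R,6E)-6-(2-hydroxyethylidene)-2-methyl-2-[(4S)-4-methylhex-5-en-1-yl]oxepan-3-ol | C=C[C@@H](C)CCC[C@]1(C)OC/C(=C/CO)CC[C@H]1O | intermediate
15 | (2S,3R,6E)-3-[(tert-butyldimethylsilyl)oxy]-6-{2-[(tert-butyldimethylsilyl)oxy]ethylidene}-2-methyl-2-[(4S)-4-methylhex-5-en-1-yl]oxepane | C=C[C@@H](C)CCC[C@]1(C)OC/C(=C/CO[Si](C)(C)C(C)(C)C)CC[C@H]1O[Si](C)(C)C(C)(C)C | intermediate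
16 | (3S)-6-[(2S,3R,6E)-3-[(tert-butyldimethylsilyl)oxy]-6-{2-[(tert-butyldimethylsilyl)oxy]ethylidene}-2-methyloxepan-2-yl]-3-methylhexan-2-one | CC(=O)[C@@H](C)CCC[C@]1(C)OC/C(=C/CO[Si](C)(C)C(C)(C)C)CC[C@H]1O[Si](C)(C)C(C)(C)C | intermediate
17 | methyl 2-hydroxy-2-methylpropanoate | COC(=O)C(C)(C)O | starting material
18 | methyl 2-methyl-2-[(triethylsilyl)oxy]propanoate | COC(=O)C(C)(C)O[Si](CC)(CC)CC | intermediate
19 | 2-methyl-2-[(triethylsilyl)oxy]propanal | O=CC(C)(C)O[Si](CC)(CC)CC | intermediate
20 | (6S)-9-[(2S,3R,6E)-3-[(tert-butyldimethylsilyl)oxy]-6-{2-[(tert-butyldimethylsilyl)oxy]ethylidene}-2-methyloxepan-2-yl]-3-hydroxy-2,6-dimethyl-2-[(triethylsilyl)oxy]nonan-5-one (aldol adduct, both carbinol epimers, present as its lithium alkoxide) | CC(C)(O[Si](CC)(CC)CC)C(O)CC(=O)[C@@H](C)CCC[C@]1(C)OC/C(=C/CO[Si](C)(C)C(C)(C)C)CC[C@H]1O[Si](C)(C)C(C)(C)C | intermediate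
21 | (6S)-9-[(2S,3R,6E)-3-[(tert-butyldimethylsilyl)oxy]-6-{2-[(tert-butyldimethylsilyl)oxy]ethylidene}-2-methyloxepan-2-yl]-2,6-dimethyl-5-oxo-2-[(triethylsilyl)oxy]nonan-3-yl methanesulfonate | CC(C)(O[Si](CC)(CC)CC)C(OS(C)(=O)=O)CC(=O)[C@@H](C)CCC[C@]1(C)OC/C(=C/CO[Si](C)(C)C(C)(C)C)CC[C@H]1O[Si](C)(C)C(C)(C)C | intermediate
22 | (3E,6S)-9-[(2S,3R,6E)-3-[(tert-butyldimethylsilyl)oxy]-6-{2-[(tert-butyldimethylsilyl)oxy]ethylidene}-2-methyloxepan-2-yl]-2,6-dimethyl-2-[(triethylsilyl)oxy]non-3-en-5-one | CC(C)(O[Si](CC)(CC)CC)/C=C/C(=O)[C@@H](C)CCC[C@]1(C)OC/C(=C/CO[Si](C)(C)C(C)(C)C)CC[C@H]1O[Si](C)(C)C(C)(C)C | intermediate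
23 | (3E,6S)-2-hydroxy-9-[(2S,3R,6E)-3-hydroxy-6-(2-hydroxyethylidene)-2-methyloxepan-2-yl]-2,6-dimethylnon-3-en-5-one | C[C@@H](CCC[C@]1(C)OC/C(=C/CO)CC[C@H]1O)C(=O)/C=C/C(C)(C)O | target

**Step count:** 16 steps in total. Longest linear sequence: 14 steps (steps 1–12, 15, 16).

**Steps most likely to fail**

Step 7. Three processes could divert the annulation. Divalent chromium may reduce the ester-stabilised radical to a chromium enolate before the cyclopropane opens, and that enolate would then add to the aldehyde and close a six-membered ring. Chromium may also capture the first radical before it meets the acceptor. The opened radical may add to a second acceptor molecule. The fallback sets out from lactone 7 and comes back at 11, using known reactions only. A Kulinkovich reaction of the lactone (EtMgBr, Ti(OiPr)4, THF) would give 1-({[(2S,6S)-1-hydroxy-2,6-dimethyloct-7-en-2-yl]oxy}methyl)cyclopropan-1-ol F1. Parikh–Doering oxidation of its primary alcohol (SO3·pyridine, DMSO, Et3N) would give (2S,6S)-2-[(1-hydroxycyclopropyl)methoxy]-2,6-dimethyloct-7-enal F2. Opening of the cyclopropanol to the zinc homoenolate (Et2Zn, THF) and intramolecular aldol addition would close the ring at C5–C6 and give (7S)-6-hydroxy-7-methyl-7-[(4S)-4-methylhex-5-en-1-yl]oxepan-3-one F3. Horner–Wadsworth–Emmons olefination (triethyl phosphonoacetate, NaH, THF) would then give 11 after removal of the (Z)-isomer. This replaces the single annulation by a homoenolate ring closure and a separate olefination whose geometry is not controlled.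

Step 9. The reduction may show poor facial selectivity if the ring oxygen next to C7 competes for the borane or the two flanks of the ketone are not told apart well enough. The fallback sets out from 11 and comes back at 13, and replaces reagent control by separation and recycling. The C6 epimers of 11 from step 7 would be separated by chromatography; the (6R)-epimer is 13. The other epimer, ethyl (2E)-[(6S,7S)-6-hydroxy-7-methyl-7-[(4S)-4-methylhex-5-en-1-yl]oxepan-3-ylidene]acetate F4, would be oxidised to 12 under the conditions of step 8, reduced without selectivity (NaBH4, CeCl3, MeOH) and returned to the separation.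

Step 12. Palladium hydride may move the terminal double bond along the chain, and the methyl-bearing carbon next to the new ketone may lose its configuration under the oxidation conditions. The fallback sets out from 15 and comes back at 16. Markovnikov hydration by oxymercuration–demercuration (Hg(OAc)2, THF/H2O; then NaBH4, NaOH) would be used, since divalent mercury adds to the unhindered terminal alkene much faster than to the trisubstituted one. It would give (3S)-6-[(2S,3R,6E)-3-[(tert-butyldimethylsilyl)oxy]-6-{2-[(tert-butyldimethylsilyl)oxy]ethylidene}-2-methyloxepan-2-yl]-3-methylhexan-2-ol F5 as both carbinol epimers. Dess–Martin oxidation would then give 16 without any palladium.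

**Further compounds**
F1 | step 7 | 1-({[(2S,6S)-1-hydroxy-2,6-dimethyloct-7-en-2-yl]oxy}methyl)cyclopropan-1-ol | OC[C@@](C)(OCC1(O)CC1)CCC[C@H](C)C=C
F2 | step 7 | (2S,6S)-2-[(1-hydroxycyclopropyl)methoxy]-2,6-dimethyloct-7-enal | O=C[C@@](C)(OCC1(O)CC1)CCC[C@H](C)C=C
F3 | step 7 | (7S)-6-hydroxy-7-methyl-7-[(4S)-4-methylhex-5-en-1-yl]oxepan-3-one (both C6 epimers) | C=C[C@@H](C)CCC[C@]1(C)OCC(=O)CCC1O
F4 | step 9 | ethyl (2E)-[(6S,7S)-6-hydroxy-7-methyl-7-[(4S)-4-methylhex-5-en-1-yl]oxepan-3-ylidene]acetate | C=C[C@@H](C)CCC[C@]1(C)OC/C(=C/C(=O)OCC)CC[C@@H]1O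
F5 | step 12 | (3S)-6-[(2S,3R,6E)-3-[(tert-butyldimethylsilyl)oxy]-6-{2-[(tert-butyldimethylsilyl)oxy]ethylidene}-2-methyloxepan-2-yl]-3-methylhexan-2-ol (both carbinol epimers) | CC(O)[C@@H](C)CCC[C@]1(C)OC/C(=C/CO[Si](C)(C)C(C)(C)C)CC[C@H]1O[Si](C)(C)C(C)(C)C
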